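Readings and results are calculated for substances that don't exist; the scatter is artificial.

- Along the time of the red run, solid substrate falls from 73 % to 2 % of the charge while target climbs, yet the remainder stays nearly constant over the readings: 22.0 % at the first reading and 25.0 % at the last.
- Taken as a concentration, this remainder is the gap: substrate present as neither solid substrate nor target, a quasi-steady pool, read as 46.7 mM on average.

- red: solid substrate 0.20 M; run made earlier
- flask: solid substrate 0.10 M; time 40 min

- red (time / min: solid substrate / %, target / %): 0.333: 73, 5; 0.500: 71, 8; 0.833: 65, 15; 1.33: 53, 19; 2.50: 32, 44; 4.00: 2, 73

(standard deviation of a reading: 1.5 percentage points)

- for target the crystals are counted in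
- as a solid, counted per litre of solution: solid substrate, crystals
- the earlier runs were read with a standard deviation of 1.5 percentage points
- on the list of suspects stand: target <-> isomer of the product; crystals <-> target; starting material <-> target; solid substrate <-> starting material
- at the start none of the solid substrate is in solution
- what has only dissolved of solid substrate counts as not reacted
- the reaction counts as stopped when no species that holds the solid substrate changes by six tenths of a point or more over the second half of the time

- at 40 min, what has stopped the reaction, if anything has (for what has run out or reacted, a solid counts together with what of it has only dissolved) (all of the solid substrate has reacted / it is still moving / forward and back rates have come level)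
- part of the solid substrate that has turned into other species by 40 min (what has only dissolved does not count)
- target at 40 min, in percent of the solid substrate charged

- Frozen extreme: if the gap kept that concentration in this flask, with half the red charge, target would end at 53.3 %.
- Drained extreme: if the gap emptied, target would take the whole charge.
- In the red run solid substrate falls, as read, by 37.8 mM min⁻¹, so the gap of that run turns over in 1.23 min, far shorter than 40 min. With 1.23 min so far under 40 min, my reckoning puts this flask at rest by the end, with rates level on the two-way steps and target between the two extremes.
- The forecast says it is still moving, with conversion 99 % (93 % to 100 %) and target 40 % (20 % to 85 %), this last figure set on the ground that “reversibility would leave more”; its target stands lower than the frozen extreme, where mine stands above it.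
- At 40 min this flask gives target 88.8 % and conversion 96.9 %, and the outcome is: forward and back rates have come level, with 0 percentage points of change over the second half.

    target ⇌ isomer of the product (K = 3.00, k = 0.0310 s⁻¹)
    crystals ⇌ target, rate k2*(cs2 - [target]) while solid is left; crystals form when [target] > cs2 (solubility = 2.70 mM, k = 0.400 s⁻¹)
    starting material ⇌ target (K = 0.880, k = 0.0170 s⁻¹)
    solid substrate ⇌ starting material, rate k4*(cs4 - [starting material]) while solid is left; crystals form when [starting material] > cs4 (solubility = 43.0 mM, k = 0.710 s⁻¹)

- The gap of this flask ends at 11.2 mM, a quarter of the 46.7 mM read on average in the red run. Kept at that concentration, it puts target at 93.4 % in the neighbour flask with 0.17 M, which holds 93.4 %.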